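(The numbers are assumed, and the outcome is calculated.)

The time allowed is long, 10 h, but the activator in this flask has a half-life of 1.28 min against its own decomposition, so you are watching a race of minutes.

substrate 0.020 M; activator 0.0240 M; time 10 h

    substrate + activator → activated form (k1 = 17.3 L mol⁻¹ min⁻¹)
    activated form → ring (k2 = 0.530 min⁻¹)
    substrate + activated form → open dimer (k3 = 12.2 L mol⁻¹ min⁻¹)
    activator → decomposed reagent (k4 = 0.543 min⁻¹)
    ring ⇌ isomer of the product (K5 = 2.01, k5 = 1.34 min⁻¹)

- which holds at 10 h: what has brought the reaction to rest, or that it has not come to rest (forward and back rates have come level / the activator has run out first / all of the substrate has reacted / it is still moving)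
- ring at 10 h, in percent of the substrate charged
- isomer of the product at 10 h, in percent of the substrate charged
- amount of ring if the flask were left three thousand times as long, in percent of the substrate charged

- a species is counted by the substrate in it: one open dimer counts as two
- the reaction counts as stopped when no species that holds the substrate changes by six tenths of a point or more over the second half of the time
- run time (flask): 10 h

The bench rule says that 1.20 equivalents of activator carry the substrate to the end. That rule counts on the activator being spent on substrate. In this flask, at the start, decomposition uses activator 1.6 times as fast as activation does, so I drop the rule for this flask.

Reckon instead with the activator's share φ, the activation rate over the sum of activation and decomposition rates at a mean substrate level S. Let g be the selectivity for ring closure: the closure rate over the sum of closure and dimer-forming rates at S. Each activated form costs 2 − g substrates.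

Start with S at the charge: φ is 0.389, g is 0.685, and 38.6 % of the substrate remains. That lowers S, so put the mean of charge and remainder back in: 54.4 % remains. A third round gives φ = 0.330, and 29.2 % of the charge reaches ring plus isomer.

Interconversion is quick, with a half-life of 0.517 min by its forward constant, so I commit to ring at 9.70 %, with twice that as isomer, and the same ring for the long wait asked about.

The forecast says the activator has run out first, with ring 9.8 % (9 % to 10.6 %), isomer 19.7 % (18 % to 21.3 %) and long-term ring 9.8 % (9 % to 10.6 %). Its grounds: “The activator decomposes within a few minutes, faster than it can convert the substrate”. Its ring stands slightly above mine.

In the simulation the activator has run out first: activator stands at 0 %, ring at 10.0 %, isomer at 20.1 % and long-term ring at 10.0 %. Decomposed reagent in this flask stands at 0.0162 M after 10.0 h, leaving 0.326 of the activator for activation, beside my φ of 0.330. Now take a neighbour flask charged with 0.0080 M of substrate, where 49 % remains: φ at its mean level is 0.159, which reckons its ring at 14.0 %, and that neighbour holds 14.0 %.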